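## Retrosynthetic overview
1. The C8′ carbinol comes last, from the C8′ methyl enone by oxazaborolidine-catalysed ketone reduction (sets 8′R).
2. The key disconnection is the C1′–O bond. The hydroxyl oxygen of a (5S,6R)-6-hydroxy dienone is joined to a pyron-6-yl carbene carbon. The resulting oxonium ylide relays itself by a [2,3] shift, which gives C1′–C2′, 1′S, 2′S and the 3′E alkene and consumes the old carbinol centre.
3. The hydroxy dienone comes from cross-metathesis (6′E enone) of the syn-crotylboration product of tiglaldehyde, which sets C5′ and the relay carbinol.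
4. The carbene precursor is the tosylhydrazone of the pyrone-6-carbaldehyde, made from 4-hydroxy-3,6-dimethyl-2-pyrone by O-methylation and SeO2 oxidation.
5. Rings: the only ring, the 2-pyrone, is bought intact, so no ring is formed in the route.

Assumption: 1, 5, 6 and 9 are catalogue compounds. Primed locants count the side chain from the carbinol carbon on pyrone C6 (C1′) to the terminal methyl (C9′). The SMILES reads 1′S,2′S (anti),5′R,8′R with 3′E and 6′E.

## Route

Step 1
Reactants: 1 4-hydroxy-3,6-dimethyl-2H-pyran-2-one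
Product: 2 4-methoxy-3,6-dimethyl-2H-pyran-2-one
Conditions: Me2SO4 (1.2 equiv), K2CO3 (1.5 equiv), acetone, reflux, 4 h
Reagents that add atoms: dimethyl sulfate, COS(=O)(=O)OC
Why: Williamson-type O-alkylation of the 4-hydroxy-2-pyrone anion with a hard methylating agent in acetone goes to the 4-oxygen and gives the 4-methoxy-2-pyrone, the usual outcome for this ring; no stereocenter is involved.

Step 2
Reactants: 2 4-methoxy-3,6-dimethyl-2H-pyran-2-one
Product: 3 4-methoxy-3-methyl-2-oxo-2H-pyran-6-carbaldehyde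
Conditions: SeO2 (2.5 equiv), 1,4-dioxane, sealed tube, 160 °C, 3 h
Reagents that add atoms: selenium dioxide, O=[Se]=O
Why: Riley oxidation (ene reaction, then [2,3] shift) picks the 6-methyl because electrophilic selenium can bond to the nucleophilic C5, whereas oxidation of the 3-methyl would need attack at the electrophilic, oxygen-bearing C4, as is established for 4-methoxy-6-methyl-2-pyrones.

Step 3
Reactants: 3 4-methoxy-3-methyl-2-oxo-2H-pyran-6-carbaldehyde
Product: 4 N′-[(E)-(4-methoxy-3-methyl-2-oxo-2H-pyran-6-yl)methylidene]-4-methylbenzenesulfonohydrazide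
Conditions: TsNHNH2 (1.05 equiv), MeOH, 23 °C, 2 h, filter
Reagents that add atoms: 4-methylbenzenesulfonohydrazide, Cc1ccc(cc1)S(=O)(=O)NN
Why: Hydrazone condensation at the very electrophilic aldehyde is much faster at room temperature than attack of the weakly nucleophilic sulfonyl hydrazide on the pyrone ring, and the E-hydrazone crystallises out.

Step 4
Reactants: 5 (E)-2-methylbut-2-enal (tiglaldehyde); 6 2-[(2Z)-but-2-en-1-yl]-4,4,5,5-tetramethyl-1,3,2-dioxaborolane ((Z)-crotylboronic acid pinacol ester)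
Product: 8 (3S,4R,5E)-3,5-dimethylhepta-1,5-dien-4-ol, via pinacol borate ester 7 (not isolated)
Conditions: 6 (1.2 equiv), (R)-TRIP [(R)-3,3′-bis(2,4,6-triisopropylphenyl)-1,1′-binaphthyl-2,2′-diyl hydrogen phosphate] (5 mol %), toluene, −30 °C, 24 h; aq. NaHCO3
Reagents that add atoms: none
Why: Chiral-phosphoric-acid-catalysed crotylboration runs through a closed chair (Zimmerman–Traxler) transition state in which the Z-crotyl geometry gives the 3,4-syn pair and (R)-TRIP directs attack to the Re face of 5, which gives 4R and therefore 3S.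

Step 5
Reactants: 8 (3S,4R,5E)-3,5-dimethylhepta-1,5-dien-4-ol; 9 3-methylbut-3-en-2-one
Product: 10 (3E,5S,6R,7E)-6-hydroxy-3,5,7-trimethylnona-3,7-dien-2-one
Conditions: 9 (5 equiv, freshly distilled), second-generation Hoveyda–Grubbs catalyst RuCl2(H2IMes)(=CH-C6H4-2-OiPr) (5 mol %), 1,4-benzoquinone (10 mol %), CH2Cl2, 40 °C, 16 h
Reagents that add atoms: none
Why: Olefin cross-metathesis pairs the only monosubstituted alkene with an excess of a 1,1-disubstituted enone that does not homodimerise; the trisubstituted tiglyl alkene is inert, thermodynamic control gives the E-enone, and benzoquinone suppresses hydride-induced alkene migration so that C5 stays intact.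

Step 6
Reactants: 4 N′-[(E)-(4-methoxy-3-methyl-2-oxo-2H-pyran-6-yl)methylidene]-4-methylbenzenesulfonohydrazide; 10 (3E,5S,6R,7E)-6-hydroxy-3,5,7-trimethylnona-3,7-dien-2-one
Product: 14 6-[(1S,2S,3E,5R,6E)-1-hydroxy-2,3,5,7-tetramethyl-8-oxonona-3,6-dien-1-yl]-4-methoxy-3-methyl-2H-pyran-2-one, via sodium salt 11 (not isolated), via diazo compound 12 (not isolated), via oxonium ylide 13 (not isolated)
Conditions: 4 (1.5 equiv), NaH (1.5 equiv), THF, 0 °C, evaporate to dryness; then 10 (1.0 equiv), Rh2(O2CCPh3)4 (2 mol %), BnEt3NCl (10 mol %), 4 Å MS, toluene (0.02 M), 40 °C, 12 h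
Reagents that add atoms: none
Why: Proposed new method: salt 11 releases the doubly vinylogous diazo ester 12 slowly (Bamford–Stevens under phase transfer), Rh2(O2CCPh3)4 converts it into an electrophilic pyron-6-yl carbene, and the hydroxyl oxygen of 10 attacks the carbene carbon to make the C1′–O bond of the target as ylide 13; the [2,3] shift should outrun the 1,2-proton shift (O–H insertion) because the ylide carbanion is delocalised into the pyrone like a vinylogous ester enolate, the allyl terminus is an electron-rich trisubstituted alkene, the carbinol is hindered, and proton shuttles are excluded (toluene, sieves, high dilution, bulky carboxylate pocket); in the five-membered envelope transition state the C5′ chain is pseudo-equatorial (3′E), the C–O bond of the 6R carbinol is exchanged on the same face for C1′–C2′ (2′S), and the pyrone sits exo, away from the C3′ methyl (E-alkene gives anti, hence 1′S); the closest known reaction types are the rhodium-catalysed tandem oxonium-ylide formation/[2,3]-sigmatropic rearrangement of donor/acceptor diazo esters with allylic alcohols and the [2,3]-Wittig rearrangement, and what is new is a hydrogen-bearing pyronyl carbene generated from a hydrazone salt, a secondary carbinol product, and full substrate control of both new centres.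

Step 7
Reactants: 14 6-[(1S,2S,3E,5R,6E)-1-hydroxy-2,3,5,7-tetramethyl-8-oxonona-3,6-dien-1-yl]-4-methoxy-3-methyl-2H-pyran-2-one
Product: 16 6-[(1S,2S,3E,5R,6E,8R)-1,8-dihydroxy-2,3,5,7-tetramethylnona-3,6-dien-1-yl]-4-methoxy-3-methyl-2H-pyran-2-one (CNP0511955.1), via bis(catecholborate) 15 (not isolated)
Conditions: (S)-Me-CBS oxazaborolidine (0.5 equiv), catecholborane (3 equiv), toluene, −78 °C, 6 h; MeOH, then aq. NaHCO3
Reagents that add atoms: none
Why: In this Corey–Bakshi–Shibata reduction the α-methylalkenyl group acts as the large and the methyl as the small ketone substituent, so the (S)-catalyst delivers hydride to give 8′R with clean 1,2-selectivity, while the free C1′ hydroxyl is only masked transiently as its borate and the pyrone and trisubstituted alkenes are untouched at −78 °C.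

## Compound list
1 | 4-hydroxy-3,6-dimethyl-2H-pyran-2-one | Cc1cc(O)c(C)c(=O)o1 | starting material
2 | 4-methoxy-3,6-dimethyl-2H-pyran-2-one | COc1cc(C)oc(=O)c1C | intermediate
3 | 4-methoxy-3-methyl-2-oxo-2H-pyran-6-carbaldehyde | COc1cc(C=O)oc(=O)c1C | intermediate
4 | N′-[(E)-(4-methoxy-3-methyl-2-oxo-2H-pyran-6-yl)methylidene]-4-methylbenzenesulfonohydrazide | COc1cc(/C=N/NS(=O)(=O)c2ccc(C)cc2)oc(=O)c1C | intermediate
5 | (E)-2-methylbut-2-enal (tiglaldehyde) | C/C=C(\C)C=O | starting material
6 | 2-[(2Z)-but-2-en-1-yl]-4,4,5,5-tetramethyl-1,3,2-dioxaborolane | C/C=C\CB1OC(C)(C)C(C)(C)O1 | starting material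
7 | 2-{[(3S,4R,5E)-3,5-dimethylhepta-1,5-dien-4-yl]oxy}-4,4,5,5-tetramethyl-1,3,2-dioxaborolane | C/C=C(\C)[C@H](OB1OC(C)(C)C(C)(C)O1)[C@@H](C)C=C | intermediate
8 | (3S,4R,5E)-3,5-dimethylhepta-1,5-dien-4-ol | C/C=C(\C)[C@H](O)[C@@H](C)C=C | intermediate
9 | 3-methylbut-3-en-2-one | CC(=O)C(C)=C | starting material
10 | (3E,5S,6R,7E)-6-hydroxy-3,5,7-trimethylnona-3,7-dien-2-one | C/C=C(\C)[C@H](O)[C@@H](C)/C=C(\C)C(C)=O | intermediate
11 | sodium salt of hydrazone 4 (N-deprotonated) | COc1cc(/C=N/[N-]S(=O)(=O)c2ccc(C)cc2)oc(=O)c1C.[Na+] | intermediate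
12 | 6-(diazomethyl)-4-methoxy-3-methyl-2H-pyran-2-one | COc1cc(C=[N+]=[N-])oc(=O)c1C | intermediate
13 | oxonium ylide: (4-methoxy-3-methyl-2-oxo-2H-pyran-6-yl)methanide carbon bonded to the protonated oxygen of 10 (5S,6R retained) | COc1cc([CH-][OH+][C@H]([C@@H](C)/C=C(\C)C(C)=O)/C(C)=C/C)oc(=O)c1C | intermediate
14 | 6-[(1S,2S,3E,5R,6E)-1-hydroxy-2,3,5,7-tetramethyl-8-oxonona-3,6-dien-1-yl]-4-methoxy-3-methyl-2H-pyran-2-one | COc1cc([C@@H](O)[C@@H](C)/C(C)=C/[C@@H](C)/C=C(\C)C(C)=O)oc(=O)c1C | intermediate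
15 | 1′,8′-bis(1,3,2-benzodioxaborol-2-yl) ether of 16 | COc1cc([C@@H](OB2Oc3ccccc3O2)[C@@H](C)/C(C)=C/[C@@H](C)/C=C(\C)[C@@H](C)OB2Oc3ccccc3O2)oc(=O)c1C | intermediate
16 | 6-[(1S,2S,3E,5R,6E,8R)-1,8-dihydroxy-2,3,5,7-tetramethylnona-3,6-dien-1-yl]-4-methoxy-3-methyl-2H-pyran-2-one | COc1cc([C@@H](O)[C@@H](C)/C(C)=C/[C@@H](C)/C=C(\C)[C@@H](C)O)oc(=O)c1C | target

## Step count and risks
Total step count: 7. Longest linear sequence: 5 (steps 1, 2, 3, 6, 7).

**Step 6 (new method).**
- Risks: a proton shift may give the O–H insertion ether instead of the [2,3] product. The C3′ methyl may let some Z-alkene/2′-epimer through. The carbene may dimerise.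
- Fallback (known chemistry: Williamson ether synthesis, [2,3]-Wittig rearrangement, cross-metathesis). It sets out from 3 and 8 and comes back to the route at 14.
- NaBH4 (MeOH, 0 °C) reduces 3 to 6-(hydroxymethyl)-4-methoxy-3-methyl-2H-pyran-2-one F1. CBr4/PPh3 (CH2Cl2, 0 °C) then converts this into 6-(bromomethyl)-4-methoxy-3-methyl-2H-pyran-2-one F2.
- The sodium alkoxide of 8 (NaH, Bu4NI, THF, 0 °C) is alkylated by F2. This makes the same C1′–O bond by SN2 and gives 6-({[(3S,4R,5E)-3,5-dimethylhepta-1,5-dien-4-yl]oxy}methyl)-4-methoxy-3-methyl-2H-pyran-2-one F3.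
- LiN(iPr)2 (THF, −78 °C) removes the vinylogously acidic pyronyl CH2 proton. The anion rearranges through the same exo envelope to 6-[(1S,2S,3E,5S)-1-hydroxy-2,3,5-trimethylhepta-3,6-dien-1-yl]-4-methoxy-3-methyl-2H-pyran-2-one F4.
- Cross-metathesis of F4 with 9 under the step 5 conditions gives 14. Compound 8 is used here instead of 10 because the methyl ketone would not survive the amide base.

**Step 5 (cross-metathesis).**
- Risks: conversion may be low when a trisubstituted enone is formed next to a branched allylic carbon, and the alkene may migrate.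
- Fallback (aldol and Wittig olefination instead of allylation and metathesis). It sets out from 5 and comes back at 10.
- The dibutylboron enolate of commercial (R)-4-benzyl-3-propionyl-1,3-oxazolidin-2-one (Bu2BOTf, Et3N, CH2Cl2, −78 to 0 °C; H2O2 work-up) adds to 5 in an Evans syn aldol. The product is (4R)-4-benzyl-3-[(2R,3R,4E)-3-hydroxy-2,4-dimethylhex-4-enoyl]-1,3-oxazolidin-2-one F5.
- MeNH(OMe)·HCl/AlMe3 (THF, 0 °C) gives (2R,3R,4E)-3-hydroxy-N-methoxy-N,2,4-trimethylhex-4-enamide F6.
- iBu2AlH (2.5 equiv, THF, −78 °C) gives (2R,3R,4E)-3-hydroxy-2,4-dimethylhex-4-enal F7, which is used crude.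
- Ph3P=C(CH3)C(O)CH3 (toluene, 60 °C) olefinates F7 E-selectively to 10.

**Step 2 (SeO2 oxidation).**
- Risks: the conditions are harsh, over-oxidation to the acid is possible, and the yield may be modest.
- Fallback (enamine formation and oxidative cleavage instead of direct C–H oxidation). It sets out from 2 and comes back at 3.
- Heating 2 with N,N-dimethylformamide dimethyl acetal (DMF, 120 °C) condenses the acidic 6-methyl to 6-[(E)-2-(dimethylamino)ethenyl]-4-methoxy-3-methyl-2H-pyran-2-one F8.
- NaIO4 (THF/H2O, 23 °C) then cleaves the enamine double bond to 3.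

## Further compounds
F1 | step 6 | 6-(hydroxymethyl)-4-methoxy-3-methyl-2H-pyran-2-one | COc1cc(CO)oc(=O)c1C
F2 | step 6 | 6-(bromomethyl)-4-methoxy-3-methyl-2H-pyran-2-one | COc1cc(CBr)oc(=O)c1C
F3 | step 6 | 6-({[(3S,4R,5E)-3,5-dimethylhepta-1,5-dien-4-yl]oxy}methyl)-4-methoxy-3-methyl-2H-pyran-2-one | COc1cc(CO[C@H]([C@@H](C)C=C)/C(C)=C/C)oc(=O)c1C
F4 | step 6 | 6-[(1S,2S,3E,5S)-1-hydroxy-2,3,5-trimethylhepta-3,6-dien-1-yl]-4-methoxy-3-methyl-2H-pyran-2-one | COc1cc([C@@H](O)[C@@H](C)/C(C)=C/[C@@H](C)C=C)oc(=O)c1C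
F5 | step 5 | (4R)-4-benzyl-3-[(2R,3R,4E)-3-hydroxy-2,4-dimethylhex-4-enoyl]-1,3-oxazolidin-2-one | C/C=C(\C)[C@H](O)[C@@H](C)C(=O)N1[C@H](Cc2ccccc2)COC1=O
F6 | step 5 | (2R,3R,4E)-3-hydroxy-N-methoxy-N,2,4-trimethylhex-4-enamide | C/C=C(\C)[C@H](O)[C@@H](C)C(=O)N(C)OC
F7 | step 5 | (2R,3R,4E)-3-hydroxy-2,4-dimethylhex-4-enal | C/C=C(\C)[C@H](O)[C@@H](C)C=O
F8 | step 2 | 6-[(E)-2-(dimethylamino)ethenyl]-4-methoxy-3-methyl-2H-pyran-2-one | COc1cc(/C=C/N(C)C)oc(=O)c1C
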